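The earlier runs and the new flask are simulated from invented constants; noise was put on by code.

The product in the elm flask reads 77.0 % at 3.00 d and 77.2 % at 5.00 d, and I ask what that plateau leaves unaccounted.

in all of them: starting material 2.1 M; free catalyst 10 mol%
- elm: temperature 100 °C; the very flask that is asked about, followed so far
- birch: temperature 95 °C; run made earlier
- flask: temperature 100 °C; time 8.0 d

| run | time / d | product / % | starting material / % |
|---|---|---|---|
| elm | 0.625 | 60.8 | 17.5 |
| elm | 1.67 | 75.5 | 0.8 |
| elm | 3.00 | 77.0 | 0 |
| elm | 5.00 | 77.2 | 0.7 |
| birch | 0.625 | 50.1 | 32.6 |
| birch | 1.67 | 73.9 | 5.3 |
| birch | 3.00 | 77.9 | 1.7 |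
| birch | 5.00 | 78.6 | 0 |

(scatter of a reading: 1 percentage point)

- red: at 8.0 d add free catalyst, 100 % of the amount charged, then wait 4.0 d
- blue: change nothing and wait 4.0 d more
- green: at 8.0 d raise the temperature by 20 K, then wait 4.0 d
- grey: at 8.0 d take out 90 % of the product then present, then wait 4.0 d

- what is taken out of product is counted as made
- additions bring no volume worth counting

- product, in percent of the starting material first charged, at 8.0 d
- which option adds most product ("none" when 2 percentage points or less is all one gets) (red / blue / green / grey / none)
- product present, with what was taken out counted in, in percent of the starting material first charged, after red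
- product present, with what was taken out counted in, in percent of the starting material first charged, after green

At the last elm reading, subtraction gives 22.1 %: this is the missing share, the charge less product less starting material, the room the product has beyond the starting material left. The early end of the elm run, at 0.625 d, gives 21.7 % by the same subtraction. At the other end, the product rises over the last interval by 0.2 percentage points in elm and 0.7 points in birch, against a scatter of 1 point. Continuing the mean of those rises, I reckon 77.9 % for the elm flask at 8.0 d. With rises of that size I can't tell lost from held, so green is my bet, not a finding.

The forecast gives 77.2 % at 8.0 d, 77.2 % after red, 77 % after green and none as the best option, reading the missing share as “a parallel, irreversible side channel”; my reckoning differs from it at 8.0 d and in the best option.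

The elm flask gives 80.4 % at 8.0 d, 82.7 % after red and 90.7 % after green. The best option is green, adding 10 points, against 2.2 points for red, 1.9 points for blue and 1.9 points for grey. So the missing share is held, and the gain from green is about half of the 22.1 % I read at 5.00 d.

    starting material + free catalyst → catalyst intermediate (k = 0.480 /M/h, Ea = 105 kJ/mol)
    starting material ⇌ dormant form (K = 20.0, k = 0.0280 /h, Ea = 120 kJ/mol, ΔH = −3.00 kJ/mol)
    catalyst intermediate → free catalyst + product (k = 4.10 /h, Ea = 98.0 kJ/mol)
    (constants at 100 °C)

At the start, the catalyst step uses starting material 3.6 times as fast as the forward step to dormant form, which is the selectivity factor. The elm flask has not come to rest at 8.00 d: its missing share is 19.4 %, standing as dormant form at 19.4 %, and the product has moved from 78.3 % at 4.00 d. The neighbour flask with 0.53 M of starting material gives 46.8 % by the same subtraction at 8.00 d. Left until 80.0 d, the elm flask reaches 97.0 % of product, with dormant form down to 2.93 %.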